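The readings are simulated with constants of no real substance; scatter was added.

**Flat target.** In delta and theta the target readings stayed flat while the starting material read 0.9% or less, so later time added nothing beyond the scatter of 0.5 percentage points. Delta averaged 94.3% of the charge and theta 90.4%. But theta differed from delta in both charge and temperature.

| flask | starting material | temperature | remark | time |
|---|---|---|---|---|
| delta | 0.28 M | 45 °C | run made earlier |  |
| theta | 0.44 M | 80 °C | run made earlier |  |
| ochre | 0.20 M |  | at 50 °C until 10 min, from then on at 110 °C | 30 min |
| grey | 0.20 M | 110 °C |  | 30 min |
| green | 0.20 M | 80 °C |  | 30 min |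
| red | 0.20 M | 50 °C |  | 30 min |

| run | time / min | target / % | starting material / % |
|---|---|---|---|
| delta | 60.0 | 94.2 | 0 |
| delta | 90.0 | 93.7 | 0 |
| delta | 150 | 94.3 | 0.4 |
| delta | 180 | 94.3 | 0 |
| delta | 300 | 94.5 | 0 |
| delta | 480 | 93.9 | 0 |
| delta | 720 | 95.0 | 0.3 |
| theta | 12.0 | 91.1 | 0 |
| theta | 20.0 | 90.7 | 0.9 |
| theta | 25.0 | 89.9 | 0.3 |
| theta | 40.0 | 89.5 | 0.6 |
| theta | 50.0 | 90.3 | 0 |
| theta | 80.0 | 91.1 | 0 |
| theta | 120 | 90.0 | 0 |

(scatter of a reading: 0.5 percentage points)

- which flask leads in amount of target, in percent of the starting material charged ("all alike" within 1.5 percentage points) (ochre / grey / green / red / all alike)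
- how much target is there at the end, in percent of the starting material charged: ochre
- how much target is there at the end, in percent of the starting material charged: grey
- how much target is there at the end, in percent of the starting material charged: green
- how much target is there at the end, in percent of the starting material charged: red

- a reading or a percentage of target counts all its forms, free or not

**First way.** I let the charge carry the loss. Lost charge divided by target and by molar charge read 0.217 M⁻¹ in delta and 0.242 M⁻¹ in theta. Their mean 0.230 M⁻¹ is my loss number, a selectivity factor for a side path that grows with the charge. The target fraction then stands on both sides of its own equation, so I iterated. Starting from a whole charge of target gave 95.4% at 0.20 M, and putting that back gave 95.6%. The four flasks share that charge, so this way gave each of them 95.6%.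

**Second way.** I let temperature carry the loss instead. Green, at theta's 80 °C, then got theta's 90.4%, which is 5.2 points below the first way.

**Which cheats.** The temperature way has two constants for two runs, so it passes through both whatever they read, and these runs do not test it. The loss number has one constant, so it could have failed, yet its two readings differed by 0.0250 M⁻¹ while the charge rose 1.57-fold, though the temperature changed between those runs too. I committed to the first way and called the flasks alike within 1.5 points. My weak point was red: delta read 0% starting material at 60.0 min, later than red's 30 min, so I assumed completion in red.

**The forecast.** It gave ochre 94%, grey 91%, green 93% and red 94.8%, with red ahead, each below my figure. Its concentration way read 95.5% and its temperature way 86.5% at grey, and it said: “I hedge between these.”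

**The flasks.** Ochre gave 96.2%, grey 96.3%, green 96.1% and red 96.2%, so the outcome was all alike, and grey stood 5.3 points above the forecast. Ochre's own loss number came to 0.195 M⁻¹, against my 0.230 M⁻¹.

    crystals ⇌ target, rate k1*(cs1 - [target]) while solid is left; crystals form when [target] > cs1 (solubility = 18.0 mM, k = 0.417 s⁻¹)
    starting material + target → side product (k = 0.0161 M⁻¹ s⁻¹, Ea = 52.0 kJ mol⁻¹)
    starting material → target, rate k3*[starting material]/(1 + ([starting material]/sat3)) (1.05 mM, k = 1.56 s⁻¹, Ea = 71.0 kJ mol⁻¹)
    (constants at 50 °C)

**The neighbour.** Ochre's neighbour, charged at 0.80 M, took the same reckoning with 0.230 M⁻¹. The first round gave 81.6% and the second 85.0%. That flask gave 85.2% of target beside 14.8% of side product.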